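Everything rests on cutting both bonds at the ester carbonyl carbon C1: C1–C2, which leads through the CH2CH2 tether to the para-disubstituted benzene ring, and C1–O to the nonadecyl chain. Flanked by the ArCH2CH2 chain and the ester oxygen, C1 is the mark of a carbonylation. A linear-selective palladium hydride alkoxycarbonylation therefore joins 4-acetoxystyrene (1), carbon monoxide (2) and nonadecan-1-ol (3) into nonadecyl 3-(4-acetoxyphenyl)propanoate (4) in one operation. The precursor is simply the bought vinylarene, its phenol masked as an acetate to damp polymerisation. Chemoselective aminolysis of that aryl acetate then gives nonadecyl 3-(4-hydroxyphenyl)propanoate (5).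

Key step: step 1

Remark on the chemistry: 1 is used as sold, with its radical inhibitor left in. Any aryl acetate lost during step 1 appears as 5 itself, so 4 and any 5 are freed of excess 1 by flash chromatography and taken into step 2 together.

Step 1
Reactants: 1 4-acetoxystyrene (1.2 equiv); 2 carbon monoxide; 3 nonadecan-1-ol (1.0 equiv)
Product: 4 nonadecyl 3-(4-acetoxyphenyl)propanoate
Conditions: Pd(OAc)2 (1 mol%), 1,2-bis(di-tert-butylphosphinomethyl)benzene (4 mol%), MsOH (5 mol%), BHT (1 mol%), CO (10 bar), dry toluene, 80 °C, 20 h
Reagents that add atoms: none
Why: Pd(OAc)2, the diphosphine and MsOH generate a cationic divalent palladium hydride that adds reversibly across the vinyl group of 1, giving interconverting branched benzylic and linear 2-arylethyl palladium species; CO inserts into the linear alkyl to form an acyl complex, and 3 cleaves it by alcoholysis, releasing 4 and returning the hydride. The closest known reaction type is the palladium-catalysed hydroalkoxycarbonylation (hydroesterification) of vinylarenes with bulky chelating bis(di-tert-butylphosphino) ligands and a sulfonic acid promoter, which is established for styrenes and for alcohols beyond methanol. No ring is closed and no stereocenter is created; the two new bonds are C2–C1 and C1–O of the ester. The selectivity needed is linear over branched, and it is imposed mainly by the ligand, whose wide bite angle and four tert-butyl groups crowd the benzylic palladium species so that only the primary alkyl should go on to acyl and ester; in the substrate, the unsubstituted terminal CH2 of the vinyl group offers that uncrowded primary position. Attack of 3 on the acyl palladium in preference to the aryl acetate is helped by keeping the acid near the amount buffered by the excess phosphine, by the apolar solvent and by the moderate temperature. The acetoxy group donates far less than a free or alkylated phenol oxygen, which holds back acid-induced oligomerisation and Markovnikov addition of the alcohol, while BHT guards against radical polymerisation.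

Step 2
Reactants: 4 nonadecyl 3-(4-acetoxyphenyl)propanoate
Product: 5 nonadecyl 3-(4-hydroxyphenyl)propanoate
Conditions: pyrrolidine (2 equiv), CH2Cl2, 0 °C to rt, 2 h; dilute aq. HCl wash; recrystallisation or flash chromatography
Reagents that add atoms: none
Why: Chemoselective aminolysis of an aryl ester: phenoxide is a far better leaving group than the nonadecyl alkoxide, so the amine should take the acetyl group off the phenol oxygen at room temperature while the unactivated alkyl ester stays intact.

Compound list
1 | 4-acetoxystyrene (4-ethenylphenyl acetate) | CC(=O)Oc1ccc(C=C)cc1 | starting material
2 | carbon monoxide | [C-]#[O+] | starting material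
3 | nonadecan-1-ol | CCCCCCCCCCCCCCCCCCCO | starting material
4 | nonadecyl 3-(4-acetoxyphenyl)propanoate | CCCCCCCCCCCCCCCCCCCOC(=O)CCc1ccc(OC(C)=O)cc1 | intermediate
5 | nonadecyl 3-(4-hydroxyphenyl)propanoate | CCCCCCCCCCCCCCCCCCCOC(=O)CCc1ccc(O)cc1 | target

Total step count: 2
Longest linear sequence: 2 steps

Steps most likely to fail: the route has only two steps, so both are given, the riskier one first.

Riskiest is step 1. Three processes could erode it: carbonylation leaking through the benzylic palladium species to the branched ester, transfer of the acetyl group from the aryl acetate to the alcohol under the acid promoter, and acid- or radical-induced oligomerisation of the vinylarene. The fallback sets out from 3 and comes back at 4, building the aryl–C3 bond instead of the C2–C1 bond so that no branched isomer can arise. Compound 3 is acylated with acryloyl chloride (Et3N, CH2Cl2, 0 °C) to give nonadecyl acrylate F1. A Mizoroki–Heck coupling of this acrylate with commercial 4-iodophenyl acetate (Pd(OAc)2, P(o-tolyl)3, Et3N, DMF, 90 °C) should give nonadecyl (E)-3-(4-acetoxyphenyl)prop-2-enoate F2. Hydrogenation of the conjugated alkene (H2 1 atm, Pd/C, EtOAc, rt) then delivers 4, which continues with step 2.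

Second is step 2. Acetyl transfer could stall, or the amine could begin to attack the nonadecyl ester on prolonged exposure. The fallback sets out from 2 and 3 and comes back at 5, changing the phenol protection to a group that leaves without any nucleophile. Commercial 4-benzyloxystyrene takes the place of 1 in the alkoxycarbonylation of step 1, with the acid loading lowered to spare the more electron-rich alkene, and should give nonadecyl 3-(4-benzyloxyphenyl)propanoate F3. Hydrogenolysis of the benzyl ether (H2 1 atm, Pd/C, THF/EtOAc, rt) then gives 5 under neutral conditions that leave the alkyl ester untouched.

Further compounds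
F1 | step 1 | nonadecyl acrylate | CCCCCCCCCCCCCCCCCCCOC(=O)C=C
F2 | step 1 | nonadecyl (E)-3-(4-acetoxyphenyl)prop-2-enoate | CCCCCCCCCCCCCCCCCCCOC(=O)/C=C/c1ccc(OC(C)=O)cc1
F3 | step 2 | nonadecyl 3-(4-benzyloxyphenyl)propanoate | CCCCCCCCCCCCCCCCCCCOC(=O)CCc1ccc(OCc2ccccc2)cc1
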